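A direct plan would first make the methylated two-ring phenol A1 by a three-component aryne reaction (lithium 2,6-dimethoxyphenoxide, 3,4,5-trimethoxybenzyne, then borylation and peroxide oxidation) and cap it with ring H by an Ullmann coupling.
It would then add A1 twice and 2,4,6-trimethoxyphenol once by one-pot iridium-catalysed C–H borylation and Chan–Lam coupling, and would strip the henicosamethyl ether A2 with BBr3.
Its weakest step would be the oxidative copper coupling, run three times on ever more precious oligomers: a di-ortho-substituted, electron-rich phenol and a crude pinacol boronate are the worst partners for this reaction, two equivalents of A1 are spent each time, and the borylation must find one C–H bond among a growing number of rings.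
The second would be the closing 21-fold BBr3 demethylation: one incomplete cleavage, ether scission or ring bromination on the octamer would give air-sensitive polyphenol mixtures that can be neither separated nor recycled.
The third would be the opening aryne aryloxy-hydroxylation, an untested three-component reaction in which protonation of the aryl anion and addition of the amide base compete, although every later step depends on its product.

**Plan of the new route**
The retrosynthesis cuts all seven ether bonds: rings C, E and G go back to one tribromo-o-benzoquinone (14), rings B, D and F to one hydroxy-aldehyde (6), ring A to iodide 8 and ring H to phenol 3.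
In rings C, E and G the hydroxyls on C3 and C4 are neighbours, and the ether carbons C1 and C6 are the β-carbons of the o-quinone that these two oxygens form; as vinylogous acyl bromides they take up two different phenoxides, one after the other, in one flask.
In rings B, D and F the ether carbon C4 lies para to C1: a formyl group on C4 is its latent oxygen (Dakin oxidation), so each of these rings gives its C1 oxygen to one quinone and, after unmasking, its C4 oxygen to the next.
The rings arise in the order A, B, then C with D, E with F, G with H, the reverse of the direct plan, and rings C, E and G become aromatic only after both of their ethers are in place.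
No aryne, C–H borylation, Chan–Lam coupling or BBr3 occurs: each chain-extending C–O bond is an addition–elimination on a quinone that cannot over-react, and the benzyl ethers, the spectator bromines and the last quinone all go in one hydrogenation.
Key step: step 8

Assumption: 3-(benzyloxy)benzene-1,2-diol (12, pyrogallol 1-benzyl ether) is taken to be purchasable. In quinone 14, C1 and C2 are the carbonyl carbons, C3 carries the benzyloxy group and C4, C5, C6 carry bromine; quinone C5, C4 and C6 become C1, C6 and C2 of rings C, E and G.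

Step 1
Reactants: 1 3,4,5-tris(benzyloxy)benzaldehyde
Product: 3 3,4,5-tris(benzyloxy)phenol, via aryl formate 2 (not isolated)
Conditions: mCPBA (1.3 equiv), CH2Cl2, 0 °C → rt; then K2CO3 (0.2 equiv), MeOH, rt
Reagents that add atoms: 3-chloroperbenzoic acid, OOC(=O)c1cccc(Cl)c1
Why: Baeyer–Villiger (Dakin-type) oxidation, in which the electron-rich trialkoxyphenyl group migrates to oxygen and methanolysis of formate 2 gives the phenol of ring H; no stereocentre is formed.

Step 2
Reactants: 4 3,5-bis(benzyloxy)phenol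
Product: 6 2,6-bis(benzyloxy)-4-hydroxybenzaldehyde, via aryl iminium chloride 5 (not isolated)
Conditions: POCl3 (1.5 equiv), DMF, 0 °C → rt; then H2O, 60 °C; crystallisation to remove the ortho-formyl isomer
Reagents that add atoms: N,N-dimethylformamide, CN(C)C=O; water, O
Why: Vilsmeier–Haack formylation, in which the chloroiminium ion should attack para to the free hydroxyl (between the two benzyloxy groups), as in the known formylation of 3,5-dimethoxyphenol to 4-hydroxy-2,6-dimethoxybenzaldehyde, and water hydrolyses iminium salt 5; no stereocentre is formed.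

Step 3
Reactants: 7 1,3,5-tris(benzyloxy)benzene
Product: 8 1,3,5-tris(benzyloxy)-2-iodobenzene
Conditions: NIS (1.05 equiv), MeCN, 0 °C → rt, dark
Reagents that add atoms: N-iodosuccinimide, O=C1CCC(=O)N1I
Why: Electrophilic aromatic iodination of a phloroglucinol triether whose three free positions are equivalent, so that mono-iodination can give only 8; no stereocentre is formed.

Step 4
Reactants: 6 2,6-bis(benzyloxy)-4-hydroxybenzaldehyde; 8 1,3,5-tris(benzyloxy)-2-iodobenzene
Product: 9 2,6-bis(benzyloxy)-4-[2,4,6-tris(benzyloxy)phenoxy]benzaldehyde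
Conditions: CuI (10 mol %), N,N-dimethylglycine hydrochloride (30 mol %), Cs2CO3 (2.5 equiv), dioxane, 100 °C, Ar
Reagents that add atoms: none
Why: Ligand-assisted Ullmann diaryl ether synthesis between an acidic, unhindered phenol and an aryl iodide, run once on cheap material to join rings A and B, with the formyl group of 6 (the latent C4 hydroxyl of ring B) keeping the phenol from being oxidised; no stereocentre is formed.

Step 5
Reactants: 9 2,6-bis(benzyloxy)-4-[2,4,6-tris(benzyloxy)phenoxy]benzaldehyde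
Product: 11 2,6-bis(benzyloxy)-4-[2,4,6-tris(benzyloxy)phenoxy]phenol, via aryl formate 10 (not isolated)
Conditions: mCPBA (1.3 equiv), CH2Cl2, 0 °C → rt; then K2CO3 (0.2 equiv), MeOH, rt
Reagents that add atoms: 3-chloroperbenzoic acid, OOC(=O)c1cccc(Cl)c1
Why: Baeyer–Villiger (Dakin-type) oxidation of a 2,6-dialkoxy-4-aryloxybenzaldehyde, whose very electron-rich aryl group migrates readily, followed by methanolysis of formate 10, uncovers the hindered phenol of ring B; no stereocentre is formed.

Step 6
Reactants: 12 3-(benzyloxy)benzene-1,2-diol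
Product: 13 3-(benzyloxy)-4,5,6-tribromobenzene-1,2-diol
Conditions: NBS (3.1 equiv), MeCN, −20 °C → rt
Reagents that add atoms: N-bromosuccinimide, O=C1CCC(=O)N1Br
Why: Electrophilic bromination of an electron-rich catechol carried to exhaustion, so that all three free positions are filled and no regiochemical choice arises; no stereocentre is formed.

Step 7
Reactants: 13 3-(benzyloxy)-4,5,6-tribromobenzene-1,2-diol
Product: 14 3-(benzyloxy)-4,5,6-tribromocyclohexa-3,5-diene-1,2-dione
Conditions: NaIO4 on silica (1.3 equiv), CH2Cl2, 0 °C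
Reagents that add atoms: none
Why: Periodate oxidation of a catechol to the o-benzoquinone, which its bromine atoms should protect from dimerisation; no stereocentre is formed.

Step 8
Reactants: 11 2,6-bis(benzyloxy)-4-[2,4,6-tris(benzyloxy)phenoxy]phenol; 14 3-(benzyloxy)-4,5,6-tribromocyclohexa-3,5-diene-1,2-dione; 6 2,6-bis(benzyloxy)-4-hydroxybenzaldehyde
Product: 18 benzylated rings A–D aldehyde, via monoaryloxy quinone 15 (not isolated), via bis(aryloxy) quinone 16 (not isolated), via catechol 17 (not isolated)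
Conditions: 14 (1.05 equiv), DMF, −20 °C, slow addition of 11 + K2CO3 (1.1 equiv); then 6 (1.5 equiv), K2CO3 (1.5 equiv), −20 → 35 °C; aq Na2S2O4, EtOAc; then BnBr (3 equiv), K2CO3 (3 equiv), DMF, 50 °C, Ar
Reagents that add atoms: benzyl bromide, BrCc1ccccc1
Why: Both ether bonds of ring C should form by vinylogous nucleophilic substitution (addition–elimination) on the o-quinone: the phenoxide of 11 adds to quinone C5, the β-carbon of the C1 carbonyl, bromide leaves, and the phenoxide of 6 then does the same at quinone C4, the β-carbon of the C2 carbonyl. The closest known reactions are the stepwise replacement of the halogens of chloranil, o-chloranil and 2,3-dichloro-1,4-naphthoquinone by two different aryloxides, and the reductive alkylation of quinones (dithionite, then an alkyl halide). No ring is closed and no stereocentre is formed: ring C enters as a six-membered dienedione and becomes aromatic only when bis(aryloxy)quinone 16 is reduced to catechol 17, which is benzylated in the same flask. The step needs site selectivity (C5 before C4) and one substitution per phenoxide: the benzyloxy group on C3 is an enol-ether donor that enriches C4 and C6 and leaves C5 as the most electrophilic C–Br carbon, the hindered phenoxide of 11 cannot go on to the more crowded C4, and the aryloxy group now on C5 enriches C6, so that only the C4–Br bond is left for the unhindered phenoxide of 6. Over-reaction is excluded because quinone 16 has no free phenol, and the formyl group of 6, the latent C4 hydroxyl of ring D, makes that phenoxide a poor electron donor towards the quinone. The remaining risk, electron transfer from the electron-rich phenoxide of 11 to the quinone, is countered by adding the phenoxide slowly to the quinone at −20 °C.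

Step 9
Reactants: 18 benzylated rings A–D aldehyde
Product: 20 rings A–D phenol, via aryl formate 19 (not isolated)
Conditions: mCPBA (1.3 equiv), CH2Cl2, 0 °C → rt; then K2CO3 (0.2 equiv), MeOH, rt
Reagents that add atoms: 3-chloroperbenzoic acid, OOC(=O)c1cccc(Cl)c1
Why: Baeyer–Villiger (Dakin-type) oxidation turns the formyl group between the two benzyloxy groups of ring D into the hindered phenol that is the next nucleophile, while aryl bromide, benzyl ethers and diaryl ethers are inert to the peracid; no stereocentre is formed.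

Step 10
Reactants: 20 rings A–D phenol; 14 3-(benzyloxy)-4,5,6-tribromocyclohexa-3,5-diene-1,2-dione; 6 2,6-bis(benzyloxy)-4-hydroxybenzaldehyde
Product: 24 benzylated rings A–F aldehyde, via monoaryloxy quinone 21 (not isolated), via bis(aryloxy) quinone 22 (not isolated), via catechol 23 (not isolated)
Conditions: 14 (1.05 equiv), DMF, −20 °C, slow addition of 20 + K2CO3 (1.1 equiv); then 6 (1.5 equiv), K2CO3 (1.5 equiv), −20 → 35 °C; aq Na2S2O4, EtOAc; then BnBr (3 equiv), K2CO3 (3 equiv), DMF, 50 °C, Ar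
Reagents that add atoms: benzyl bromide, BrCc1ccccc1
Why: The same one-flask sequence as in step 8 (two vinylogous nucleophilic substitutions on quinone 14, then dithionite reduction and benzylation of the catechol) should build ring E between rings D and F with the same site selectivity; no stereocentre is formed.

Step 11
Reactants: 24 benzylated rings A–F aldehyde
Product: 26 rings A–F phenol, via aryl formate 25 (not isolated)
Conditions: mCPBA (1.3 equiv), CH2Cl2, 0 °C → rt; then K2CO3 (0.2 equiv), MeOH, rt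
Reagents that add atoms: 3-chloroperbenzoic acid, OOC(=O)c1cccc(Cl)c1
Why: Baeyer–Villiger (Dakin-type) oxidation of the ring F aldehyde and methanolysis of formate 25 should give the hindered phenol of ring F; no stereocentre is formed.

Step 12
Reactants: 26 rings A–F phenol; 14 3-(benzyloxy)-4,5,6-tribromocyclohexa-3,5-diene-1,2-dione; 3 3,4,5-tris(benzyloxy)phenol
Product: 28 octamer o-quinone, via monoaryloxy quinone 27 (not isolated)
Conditions: 14 (1.05 equiv), DMF, −20 °C, slow addition of 26 + K2CO3 (1.1 equiv); then 3 (1.3 equiv), K2CO3 (1.3 equiv), −20 °C → rt, Ar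
Reagents that add atoms: none
Why: Two vinylogous nucleophilic substitutions on quinone 14 as in step 8, the hindered phenoxide of 26 taking quinone C5 and the unhindered phenoxide of 3 taking quinone C4, should complete the chain with ring G still at the quinone stage; no stereocentre is formed.

Step 13
Reactants: 28 octamer o-quinone
Product: 29 CNP0206369.0
Conditions: H2 (3 atm), Pd(OH)2/C, NaOAc (3.3 equiv), degassed THF/MeOH, rt; filtration under Ar; Sephadex LH-20, degassed MeOH
Reagents that add atoms: none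
Why: Catalytic hydrogenation should reduce the o-quinone of ring G to the catechol, cleave all nineteen benzyl ethers and remove the three aryl bromides in one reducing, near-neutral operation (NaOAc takes up HBr), so that the air-sensitive polyphenol never meets base, Lewis acid or oxidant; no stereocentre is present.

**Compound list**
1 | 3,4,5-tris(benzyloxy)benzaldehyde | O=Cc1cc(OCc2ccccc2)c(OCc2ccccc2)c(OCc2ccccc2)c1 | starting material
2 | 3,4,5-tris(benzyloxy)phenyl formate | O=COc1cc(OCc2ccccc2)c(OCc2ccccc2)c(OCc2ccccc2)c1 | intermediate (not isolated)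
3 | 3,4,5-tris(benzyloxy)phenol (ring H unit) | Oc1cc(OCc2ccccc2)c(OCc2ccccc2)c(OCc2ccccc2)c1 | intermediate
4 | 3,5-bis(benzyloxy)phenol | Oc1cc(OCc2ccccc2)cc(OCc2ccccc2)c1 | starting material
5 | [2,6-bis(benzyloxy)-4-hydroxybenzylidene]dimethyliminium chloride | C[N+](C)=Cc1c(OCc2ccccc2)cc(O)cc1OCc1ccccc1.[Cl-] | intermediate (not isolated)
6 | 2,6-bis(benzyloxy)-4-hydroxybenzaldehyde (unit for rings B, D and F) | O=Cc1c(OCc2ccccc2)cc(O)cc1OCc1ccccc1 | intermediate
7 | 1,3,5-tris(benzyloxy)benzene | c1ccccc1COc1cc(OCc2ccccc2)cc(OCc2ccccc2)c1 | starting material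
8 | 1,3,5-tris(benzyloxy)-2-iodobenzene (ring A unit) | c1ccccc1COc1cc(OCc2ccccc2)c(I)c(OCc2ccccc2)c1 | intermediate
9 | 2,6-bis(benzyloxy)-4-[2,4,6-tris(benzyloxy)phenoxy]benzaldehyde (rings A–B) | c1ccccc1COc1cc(OCc2ccccc2)c(Oc2cc(OCc3ccccc3)c(C=O)c(OCc3ccccc3)c2)c(OCc2ccccc2)c1 | intermediate
10 | 2,6-bis(benzyloxy)-4-[2,4,6-tris(benzyloxy)phenoxy]phenyl formate | c1ccccc1COc1cc(OCc2ccccc2)c(Oc2cc(OCc3ccccc3)c(OC=O)c(OCc3ccccc3)c2)c(OCc2ccccc2)c1 | intermediate (not isolated)
11 | 2,6-bis(benzyloxy)-4-[2,4,6-tris(benzyloxy)phenoxy]phenol (rings A–B, free hindered OH on ring B) | c1ccccc1COc1cc(OCc2ccccc2)c(Oc2cc(OCc3ccccc3)c(O)c(OCc3ccccc3)c2)c(OCc2ccccc2)c1 | intermediate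
12 | 3-(benzyloxy)benzene-1,2-diol | Oc1c(O)c(OCc2ccccc2)ccc1 | starting material
13 | 3-(benzyloxy)-4,5,6-tribromobenzene-1,2-diol | Oc1c(O)c(OCc2ccccc2)c(Br)c(Br)c1Br | intermediate
14 | 3-(benzyloxy)-4,5,6-tribromocyclohexa-3,5-diene-1,2-dione (o-quinone unit for rings C, E and G) | O=C1C(=O)C(OCc2ccccc2)=C(Br)C(Br)=C1Br | intermediate
15 | quinone 14 in which the bromine on C5 is replaced by the phenoxy oxygen of 11 | c1ccccc1COc1cc(OCc2ccccc2)c(Oc2cc(OCc3ccccc3)c(OC3=C(Br)C(=O)C(=O)C(OCc4ccccc4)=C3Br)c(OCc3ccccc3)c2)c(OCc2ccccc2)c1 | intermediate (not isolated)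
16 | 15 in which the bromine on quinone C4 is replaced by a 3,5-bis(benzyloxy)-4-formylphenoxy group (the oxygen of 6) | c1ccccc1COc1cc(OCc2ccccc2)c(Oc2cc(OCc3ccccc3)c(OC3=C(Br)C(=O)C(=O)C(OCc4ccccc4)=C3Oc3cc(OCc4ccccc4)c(C=O)c(OCc4ccccc4)c3)c(OCc3ccccc3)c2)c(OCc2ccccc2)c1 | intermediate (not isolated)
17 | catechol formed by reduction of the two carbonyl groups of 16 | c1ccccc1COc1cc(OCc2ccccc2)c(Oc2cc(OCc3ccccc3)c(Oc3c(Br)c(O)c(O)c(OCc4ccccc4)c3Oc3cc(OCc4ccccc4)c(C=O)c(OCc4ccccc4)c3)c(OCc3ccccc3)c2)c(OCc2ccccc2)c1 | intermediate (not isolated)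
18 | benzylated rings A–D aldehyde: 17 with both catechol hydroxyls benzylated (ring C is 2-bromo-3,4,5-tris(benzyloxy)benzene-1,6-diyl; ring D carries the formyl group between its two benzyloxy groups) | c1ccccc1COc1cc(OCc2ccccc2)c(Oc2cc(OCc3ccccc3)c(Oc3c(Br)c(OCc4ccccc4)c(OCc4ccccc4)c(OCc4ccccc4)c3Oc3cc(OCc4ccccc4)c(C=O)c(OCc4ccccc4)c3)c(OCc3ccccc3)c2)c(OCc2ccccc2)c1 | intermediate
19 | formate ester of 20 (18 with the formyl group replaced by OCHO) | c1ccccc1COc1cc(OCc2ccccc2)c(Oc2cc(OCc3ccccc3)c(Oc3c(Br)c(OCc4ccccc4)c(OCc4ccccc4)c(OCc4ccccc4)c3Oc3cc(OCc4ccccc4)c(OC=O)c(OCc4ccccc4)c3)c(OCc3ccccc3)c2)c(OCc2ccccc2)c1 | intermediate (not isolated)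
20 | rings A–D phenol: 18 with the formyl group of ring D replaced by OH | c1ccccc1COc1cc(OCc2ccccc2)c(Oc2cc(OCc3ccccc3)c(Oc3c(Br)c(OCc4ccccc4)c(OCc4ccccc4)c(OCc4ccccc4)c3Oc3cc(OCc4ccccc4)c(O)c(OCc4ccccc4)c3)c(OCc3ccccc3)c2)c(OCc2ccccc2)c1 | intermediate
21 | quinone 14 in which the bromine on C5 is replaced by the ring D oxygen of 20 | c1ccccc1COc1cc(OCc2ccccc2)c(Oc2cc(OCc3ccccc3)c(Oc3c(Br)c(OCc4ccccc4)c(OCc4ccccc4)c(OCc4ccccc4)c3Oc3cc(OCc4ccccc4)c(OC4=C(Br)C(=O)C(=O)C(OCc5ccccc5)=C4Br)c(OCc4ccccc4)c3)c(OCc3ccccc3)c2)c(OCc2ccccc2)c1 | intermediate (not isolated)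
22 | 21 in which the bromine on quinone C4 is replaced by a 3,5-bis(benzyloxy)-4-formylphenoxy group | c1ccccc1COc1cc(OCc2ccccc2)c(Oc2cc(OCc3ccccc3)c(Oc3c(Br)c(OCc4ccccc4)c(OCc4ccccc4)c(OCc4ccccc4)c3Oc3cc(OCc4ccccc4)c(OC4=C(Br)C(=O)C(=O)C(OCc5ccccc5)=C4Oc4cc(OCc5ccccc5)c(C=O)c(OCc5ccccc5)c4)c(OCc4ccccc4)c3)c(OCc3ccccc3)c2)c(OCc2ccccc2)c1 | intermediate (not isolated)
23 | catechol formed by reduction of the two carbonyl groups of 22 | c1ccccc1COc1cc(OCc2ccccc2)c(Oc2cc(OCc3ccccc3)c(Oc3c(Br)c(OCc4ccccc4)c(OCc4ccccc4)c(OCc4ccccc4)c3Oc3cc(OCc4ccccc4)c(Oc4c(Br)c(O)c(O)c(OCc5ccccc5)c4Oc4cc(OCc5ccccc5)c(C=O)c(OCc5ccccc5)c4)c(OCc4ccccc4)c3)c(OCc3ccccc3)c2)c(OCc2ccccc2)c1 | intermediate (not isolated)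
24 | benzylated rings A–F aldehyde: 23 with both catechol hydroxyls benzylated (ring E is 2-bromo-3,4,5-tris(benzyloxy)benzene-1,6-diyl; ring F carries the formyl group) | c1ccccc1COc1cc(OCc2ccccc2)c(Oc2cc(OCc3ccccc3)c(Oc3c(Br)c(OCc4ccccc4)c(OCc4ccccc4)c(OCc4ccccc4)c3Oc3cc(OCc4ccccc4)c(Oc4c(Br)c(OCc5ccccc5)c(OCc5ccccc5)c(OCc5ccccc5)c4Oc4cc(OCc5ccccc5)c(C=O)c(OCc5ccccc5)c4)c(OCc4ccccc4)c3)c(OCc3ccccc3)c2)c(OCc2ccccc2)c1 | intermediate
25 | formate ester of 26 (24 with the formyl group replaced by OCHO) | c1ccccc1COc1cc(OCc2ccccc2)c(Oc2cc(OCc3ccccc3)c(Oc3c(Br)c(OCc4ccccc4)c(OCc4ccccc4)c(OCc4ccccc4)c3Oc3cc(OCc4ccccc4)c(Oc4c(Br)c(OCc5ccccc5)c(OCc5ccccc5)c(OCc5ccccc5)c4Oc4cc(OCc5ccccc5)c(OC=O)c(OCc5ccccc5)c4)c(OCc4ccccc4)c3)c(OCc3ccccc3)c2)c(OCc2ccccc2)c1 | intermediate (not isolated)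
26 | rings A–F phenol: 24 with the formyl group of ring F replaced by OH | c1ccccc1COc1cc(OCc2ccccc2)c(Oc2cc(OCc3ccccc3)c(Oc3c(Br)c(OCc4ccccc4)c(OCc4ccccc4)c(OCc4ccccc4)c3Oc3cc(OCc4ccccc4)c(Oc4c(Br)c(OCc5ccccc5)c(OCc5ccccc5)c(OCc5ccccc5)c4Oc4cc(OCc5ccccc5)c(O)c(OCc5ccccc5)c4)c(OCc4ccccc4)c3)c(OCc3ccccc3)c2)c(OCc2ccccc2)c1 | intermediate
27 | quinone 14 in which the bromine on C5 is replaced by the ring F oxygen of 26 | c1ccccc1COc1cc(OCc2ccccc2)c(Oc2cc(OCc3ccccc3)c(Oc3c(Br)c(OCc4ccccc4)c(OCc4ccccc4)c(OCc4ccccc4)c3Oc3cc(OCc4ccccc4)c(Oc4c(Br)c(OCc5ccccc5)c(OCc5ccccc5)c(OCc5ccccc5)c4Oc4cc(OCc5ccccc5)c(OC5=C(Br)C(=O)C(=O)C(OCc6ccccc6)=C5Br)c(OCc5ccccc5)c4)c(OCc4ccccc4)c3)c(OCc3ccccc3)c2)c(OCc2ccccc2)c1 | intermediate (not isolated)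
28 | octamer o-quinone: 27 in which the bromine on quinone C4 is replaced by a 3,4,5-tris(benzyloxy)phenoxy group (ring H); ring G is the 3-(benzyloxy)-6-bromo-1,2-dione | c1ccccc1COc1cc(OCc2ccccc2)c(Oc2cc(OCc3ccccc3)c(Oc3c(Br)c(OCc4ccccc4)c(OCc4ccccc4)c(OCc4ccccc4)c3Oc3cc(OCc4ccccc4)c(Oc4c(Br)c(OCc5ccccc5)c(OCc5ccccc5)c(OCc5ccccc5)c4Oc4cc(OCc5ccccc5)c(OC5=C(Br)C(=O)C(=O)C(OCc6ccccc6)=C5Oc5cc(OCc6ccccc6)c(OCc6ccccc6)c(OCc6ccccc6)c5)c(OCc5ccccc5)c4)c(OCc4ccccc4)c3)c(OCc3ccccc3)c2)c(OCc2ccccc2)c1 | intermediate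
29 | CNP0206369.0 (achiral; 21 free hydroxyls, seven diaryl ether bonds) | Oc1cc(O)c(Oc2cc(O)c(Oc3cc(O)c(O)c(O)c3Oc3cc(O)c(Oc4cc(O)c(O)c(O)c4Oc4cc(O)c(Oc5cc(O)c(O)c(O)c5Oc5cc(O)c(O)c(O)c5)c(O)c4)c(O)c3)c(O)c2)c(O)c1 | target

Total step count: 13. Longest linear sequence: 9 steps (7 → 8 → 9 → 11 → 18 → 20 → 24 → 26 → 28 → 29; steps 3, 4, 5, 8, 9, 10, 11, 12, 13).

Steps most likely to fail:

Step 8 (steps 10 and 12 repeat the operation and share the risk). The electron-rich, hindered phenoxide may transfer an electron to the strongly oxidising tribromoquinone, so that the phenol is oxidised instead of substituting, or it may attack the wrong β-carbon. The fallback keeps the hindered phenol away from quinone 14. It sets out from 14, which would first be treated with potassium 4-nitrophenoxide, a phenoxide that cannot be oxidised (MeCN, −20 °C), to give the relay quinone 3-(benzyloxy)-4,6-dibromo-5-(4-nitrophenoxy)cyclohexa-3,5-diene-1,2-dione F1. The phenoxide of 11 would then displace 4-nitrophenoxide from C5 by vinylogous transesterification of this milder aryloxyquinone (K2CO3, DMF, 0 °C). This comes back to the route at 15, which is carried on with 6, dithionite and benzyl bromide as in step 8.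

Step 13. Hydrogen bromide from the three C–Br bonds may poison the catalyst, so that hydrogenolysis stalls at partly benzylated, air-sensitive polyphenols that can be neither driven to completion nor separated. The fallback separates the tasks and sets out from 28. Aqueous Na2S2O4, then Pd(OAc)2/PPh3 with HCO2Na (DMF, 90 °C), would reduce the quinone and remove the three bromines without touching the benzyl ethers. This would give the debrominated octamer catechol F2. BCl3 with pentamethylbenzene as cation scavenger (CH2Cl2, −78 °C) would then cleave the nineteen benzyl ethers without hydrogen, coming back to the route at 29.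

Step 4. The formyl-bearing phenoxide of 6 is a weak nucleophile and the aryl–copper species from the doubly ortho-substituted, electron-rich iodide is slow to form, so protodeiodination may outrun C–O bond formation. The fallback reverses the polarity of the A–B bond and sets out from 8. Copper-catalysed hydroxylation (CuI, 1,10-phenanthroline, KOH, DMSO/H2O, 100 °C) would give 2,4,6-tris(benzyloxy)phenol F3. Its bulky phenoxide would displace the para fluorine of 2,4,6-trifluorobenzaldehyde (K2CO3, DMF, 0 °C → rt) to give 2,6-difluoro-4-[2,4,6-tris(benzyloxy)phenoxy]benzaldehyde F4. Benzyl alcohol/NaH (THF, 0 °C → rt) would then replace the two fluorines ortho to the formyl group, coming back to the route at 9.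

Further compounds
F1 | step 8 | 3-(benzyloxy)-4,6-dibromo-5-(4-nitrophenoxy)cyclohexa-3,5-diene-1,2-dione | O=C1C(=O)C(OCc2ccccc2)=C(Br)C(Oc2ccc(cc2)[N+](=O)[O-])=C1Br
F2 | step 13 | debrominated octamer catechol (28 with the three bromines replaced by hydrogen and the ring G dione reduced to the 1,2-diol; nineteen benzyl ethers kept) | c1ccccc1COc1cc(OCc2ccccc2)c(Oc2cc(OCc3ccccc3)c(Oc3cc(OCc4ccccc4)c(OCc4ccccc4)c(OCc4ccccc4)c3Oc3cc(OCc4ccccc4)c(Oc4cc(OCc5ccccc5)c(OCc5ccccc5)c(OCc5ccccc5)c4Oc4cc(OCc5ccccc5)c(Oc5cc(O)c(O)c(OCc6ccccc6)c5Oc5cc(OCc6ccccc6)c(OCc6ccccc6)c(OCc6ccccc6)c5)c(OCc5ccccc5)c4)c(OCc4ccccc4)c3)c(OCc3ccccc3)c2)c(OCc2ccccc2)c1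
F3 | step 4 | 2,4,6-tris(benzyloxy)phenol | Oc1c(OCc2ccccc2)cc(OCc2ccccc2)cc1OCc1ccccc1
F4 | step 4 | 2,6-difluoro-4-[2,4,6-tris(benzyloxy)phenoxy]benzaldehyde | O=Cc1c(F)cc(Oc2c(OCc3ccccc3)cc(OCc3ccccc3)cc2OCc2ccccc2)cc1F
A1 | direct plan | 6-(2,6-dimethoxyphenoxy)-2,3,4-trimethoxyphenol | COc1cccc(OC)c1Oc1cc(OC)c(OC)c(OC)c1O
A2 | direct plan | henicosa-O-methyl ether of the target | COc1cc(OC)c(Oc2cc(OC)c(Oc3cc(OC)c(OC)c(OC)c3Oc3cc(OC)c(Oc4cc(OC)c(OC)c(OC)c4Oc4cc(OC)c(Oc5cc(OC)c(OC)c(OC)c5Oc5cc(OC)c(OC)c(OC)c5)c(OC)c4)c(OC)c3)c(OC)c2)c(OC)c1
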